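**Plan**

1. Locants: C1 = quaternary C(OH)(CH2OH), C2 = CH(OH), C3 = CH(OBz), C4=C5, C6 = CH(OBz), C7 = CH2OH. The target is (1R,2R,3R,6S): all four ring oxygens are cis and C7 is trans to them.
2. Retrosynthesis: the benzoates and the O1/O2 hydroxyls are removed to a cis-cyclohexa-2,5-diene-1,4-diol, the C1–C2 cis-diol being the retron of a C1=C2 alkene. Then C4=C5 and C1=C2 are cut together, which splits the carbocycle into two 1,4-dien-3-ol halves: C2–C3–C4 (divinylcarbinol) and C5–C6–C1(C7).
3. Enabling feature: O3 and O6 are cis-1,4 across the six-membered ring, so one temporary O–Si–O bridge can carry both halves, and the C4=C5 alkene lies directly opposite the C1–C2 bond.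
4. Forward order: silaketal, then double ring-closing metathesis (seven-membered dioxasilepine with C4=C5 first, then the bridged six-membered carbocycle with C1=C2), unbridging, directed osmylation of C1=C2, benzoylation of O3/O6, acid unmasking.
5. Stereochemistry: C6 from lipase resolution of the dienol; C3 from tether-enforced cis selection between two diastereotopic vinyl groups; C1 and C2 from hydrogen-bond-directed syn osmylation by the two cis hydroxyls.

Key step: step 5

**Route**

Step 1
Reactants: 1 2-bromoprop-2-en-1-ol
Product: 2 [(2-bromoprop-2-en-1-yl)oxy](tert-butyl)dimethylsilane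
Conditions: TBSCl, imidazole, CH2Cl2, 0 °C to rt
Reagents that add atoms: tert-butyl(chloro)dimethylsilane, CC(C)(C)[Si](C)(C)Cl
Why: Silyl ether formation at a primary allylic alcohol is routine, and the vinyl bromide is inert to these conditions.

Step 2
Reactants: 2 [(2-bromoprop-2-en-1-yl)oxy](tert-butyl)dimethylsilane; 3 prop-2-enal (acrolein)
Product: 4 rac-2-({[tert-butyl(dimethyl)silyl]oxy}methyl)penta-1,4-dien-3-ol
Conditions: CrCl2 (4 equiv), NiCl2 (2 mol %), DMF, rt; aqueous work-up
Reagents that add atoms: none
Why: In this Nozaki–Hiyama–Kishi reaction the alkenylchromium species made from the vinyl bromide under NiCl2 catalysis should add 1,2 to the enal and tolerate the neighbouring silyloxy group, giving the doubly allylic alcohol with C6 formed as a racemate.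

Step 3
Reactants: 4 rac-2-({[tert-butyl(dimethyl)silyl]oxy}methyl)penta-1,4-dien-3-ol
Product: 5 (3S)-2-({[tert-butyl(dimethyl)silyl]oxy}methyl)penta-1,4-dien-3-ol
Conditions: immobilised Candida antarctica lipase B, vinyl acetate, hexane, 30 °C, taken to about 55–60 % conversion; chromatography
Reagents that add atoms: none
Why: In this lipase-catalysed kinetic resolution (transesterification) the empirical size rule for secondary alcohols predicts faster acetylation of the (R)-alcohol (large 2-substituted alkenyl arm, small vinyl arm), so the (S)-alcohol carrying the C6 configuration of the target should be recovered in high enantiomeric purity once conversion passes one half.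

Step 4
Reactants: 5 (3S)-2-({[tert-butyl(dimethyl)silyl]oxy}methyl)penta-1,4-dien-3-ol; 6 penta-1,4-dien-3-ol
Product: 8 {[(3S)-2-({[tert-butyl(dimethyl)silyl]oxy}methyl)penta-1,4-dien-3-yl]oxy}(penta-1,4-dien-3-yloxy)di(propan-2-yl)silane, via chlorosilane 7 (not isolated)
Conditions: iPr2SiCl2 (1.1 equiv), imidazole, CH2Cl2, 0 °C; then 6 (1.5 equiv), DMAP, rt
Reagents that add atoms: dichlorodi(propan-2-yl)silane, CC(C)[Si](Cl)(Cl)C(C)C
Why: Stepwise silyl ether formation (temporary silicon tether) should work because the hindered dichlorosilane takes up one secondary alkoxide at 0 °C and the second only with DMAP at room temperature, leaving the stereocenter untouched.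

Step 5
Reactants: 8 {[(3S)-2-({[tert-butyl(dimethyl)silyl]oxy}methyl)penta-1,4-dien-3-yl]oxy}(penta-1,4-dien-3-yloxy)di(propan-2-yl)silane
Product: 10 (1R,5S)-6-({[tert-butyl(dimethyl)silyl]oxy}methyl)-3,3-di(propan-2-yl)-2,4-dioxa-3-silabicyclo[3.2.2]nona-6,8-diene, via cis-dioxasilepine 9 (not isolated)
Conditions: second-generation Grubbs catalyst (10 mol %), 1,4-benzoquinone (20 mol %), toluene (2 mM), 70 °C, closed vessel first, then slow argon sparge
Reagents that add atoms: none
Why: Two consecutive ring-closing olefin metatheses run on one ruthenium alkylidene by the usual [2+2]/retro-[2+2] cycle, each releasing ethene: the first joins the vinyl groups of the two halves (C4=C5) and the second joins the remaining vinyl group on C3 to the 1,1-disubstituted alkene on C6 (C1=C2), so the whole carbocycle is assembled from two dienols in one operation. The closest known reactions are the temporary-silicon-tethered ring-closing metathesis of bis-allylic silaketals to cis-dioxasilepines, the ring-closing metathesis of 1,4,7-trienes to cyclohexa-1,4-dienes, and ring-closing metatheses that form bridged bicyclic alkenes. The first closure forms the seven-membered 1,3-dioxa-2-silacyclohept-5-ene ring (Z alkene enforced by ring size), and the second closes the six-membered carbocycle across its 4,7-positions to give the 2,4-dioxa-3-silabicyclo[3.2.2]nona-6,8-diene. The new stereocenter C3 arises by selection between the two diastereotopic vinyl groups of the divinylcarbinol half and is controlled by the C6 stereocenter through the tether, because the cis-4,7-disubstituted ring is the preferred pseudo-diequatorial closure and the only one whose arms can reach each other for the second closure, while a trans closure can reopen with the ethene kept in the vessel. The step needs cis group selection, cyclisation over oligomerisation, and use of the sluggish 1,1-disubstituted alkene only as the last, intramolecular partner; the tether, high dilution and initiation on the monosubstituted vinyl groups should secure these. In the bridged product both carbinol C–H bonds are bridgeheads, which protects this cyclohexa-1,4-diene from aromatisation until the diol is needed.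

Step 6
Reactants: 10 (1R,5S)-6-({[tert-butyl(dimethyl)silyl]oxy}methyl)-3,3-di(propan-2-yl)-2,4-dioxa-3-silabicyclo[3.2.2]nona-6,8-diene
Product: 11 (1S,4R)-2-({[tert-butyl(dimethyl)silyl]oxy}methyl)cyclohexa-2,5-diene-1,4-diol (1,4-cis)
Conditions: TBAF (2.2 equiv), AcOH (2.2 equiv), THF, −20 °C; pH 7 buffer, used at once
Reagents that add atoms: none
Why: In this fluoride desilylation the dialkoxysilane silicon is far more electrophilic than that of the primary silyl ether, so buffered fluoride in the cold should release the cis-diol selectively with both C–O bonds intact, while buffer and low temperature guard the doubly allylic diol against dehydrative aromatisation.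

Step 7
Reactants: 11 (1S,4R)-2-({[tert-butyl(dimethyl)silyl]oxy}methyl)cyclohexa-2,5-diene-1,4-diol
Product: 12 osmate ester: TMEDA-chelated dioxoosmium (hexavalent osmium) bound through O1 and O2 of the all-cis 7-O-silylated 1-(hydroxymethyl)cyclohex-4-ene-1,2,3,6-tetrol, free hydroxyls at C3 and C6, ring configured as in 14
Conditions: OsO4 (1.05 equiv), TMEDA (1.1 equiv), CH2Cl2, −78 °C
Reagents that add atoms: osmium tetroxide, O=[Os](=O)(=O)=O; N,N,N′,N′-tetramethylethane-1,2-diamine, CN(C)CCN(C)C
Why: In this hydrogen-bond-directed osmylation ([3+2] addition of the OsO4·TMEDA complex) the two cis allylic hydroxyls should bind the oxo ligands and deliver osmium to their own face of the more electron-rich trisubstituted C1=C2 alkene, which sets C1 and C2 with all four ring oxygens cis and leaves the new diol masked as the stable chelated osmate ester.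

Step 8
Reactants: 12 osmate ester with free hydroxyls at C3 and C6
Product: 13 3,6-di-O-benzoyl derivative of osmate ester 12
Conditions: BzCl (3 equiv), pyridine, DMAP (cat.), CH2Cl2, 0 °C to rt
Reagents that add atoms: benzoyl chloride, O=C(Cl)c1ccccc1
Why: Esterification can only occur at O3 and O6, because O1 and O2 are locked in the osmate ester and O7 is silylated, so acylation with BzCl/DMAP should place both benzoates without further protecting groups.

Step 9
Reactants: 13 3,6-di-O-benzoyl derivative of osmate ester 12
Product: 14 (1R,2R,3R,6S)-1-(hydroxymethyl)cyclohex-4-ene-1,2,3,6-tetrol 3,6-dibenzoate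
Conditions: HCl (conc., 5 equiv), MeOH, rt
Reagents that add atoms: none
Why: Acidic methanolysis should release the C1/C2 diol from osmium as OsO2Cl2(TMEDA) and cleave the primary silyl ether in the same flask, under conditions where secondary benzoates should neither hydrolyse nor migrate appreciably.

**Compound list**

1 | 2-bromoprop-2-en-1-ol | C=C(Br)CO | starting material
2 | [(2-bromoprop-2-en-1-yl)oxy](tert-butyl)dimethylsilane | C=C(Br)CO[Si](C)(C)C(C)(C)C | intermediate
3 | prop-2-enal (acrolein) | C=CC=O | starting material
4 | rac-2-({[tert-butyl(dimethyl)silyl]oxy}methyl)penta-1,4-dien-3-ol | C=CC(O)C(=C)CO[Si](C)(C)C(C)(C)C | intermediate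
5 | (3S)-2-({[tert-butyl(dimethyl)silyl]oxy}methyl)penta-1,4-dien-3-ol | C=C[C@H](O)C(=C)CO[Si](C)(C)C(C)(C)C | intermediate
6 | penta-1,4-dien-3-ol (divinylcarbinol) | C=CC(O)C=C | starting material
7 | {[(3S)-2-({[tert-butyl(dimethyl)silyl]oxy}methyl)penta-1,4-dien-3-yl]oxy}(chloro)di(propan-2-yl)silane | C=C[C@H](O[Si](Cl)(C(C)C)C(C)C)C(=C)CO[Si](C)(C)C(C)(C)C | intermediate
8 | {[(3S)-2-({[tert-butyl(dimethyl)silyl]oxy}methyl)penta-1,4-dien-3-yl]oxy}(penta-1,4-dien-3-yloxy)di(propan-2-yl)silane | C=C[C@H](O[Si](C(C)C)(C(C)C)OC(C=C)C=C)C(=C)CO[Si](C)(C)C(C)(C)C | intermediate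
9 | (4S,7S)-4-(3-{[tert-butyl(dimethyl)silyl]oxy}prop-1-en-2-yl)-7-ethenyl-2,2-di(propan-2-yl)-4,7-dihydro-1,3,2-dioxasilepine (4,7-cis) | CC(C)[Si]1(C(C)C)O[C@H](C(=C)CO[Si](C)(C)C(C)(C)C)C=C[C@H](C=C)O1 | intermediate
10 | (1R,5S)-6-({[tert-butyl(dimethyl)silyl]oxy}methyl)-3,3-di(propan-2-yl)-2,4-dioxa-3-silabicyclo[3.2.2]nona-6,8-diene | CC(C)[Si]1(C(C)C)O[C@H]2C=C[C@@H](O1)C=C2CO[Si](C)(C)C(C)(C)C | intermediate
11 | (1S,4R)-2-({[tert-butyl(dimethyl)silyl]oxy}methyl)cyclohexa-2,5-diene-1,4-diol (1,4-cis) | O[C@H]1C=C[C@@H](O)C=C1CO[Si](C)(C)C(C)(C)C | intermediate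
12 | osmate ester: OsO2(TMEDA) (hexavalent osmium) bound through O1 and O2; O7 silylated; free OH at C3 and C6; all four ring oxygens cis | CC(C)(C)[Si](C)(C)OC[C@]12O[Os-2]3(=O)(=O)([N+](C)(C)CC[N+]3(C)C)O[C@@H]2[C@H](O)C=C[C@@H]1O | intermediate
13 | 3,6-di-O-benzoyl derivative of osmate ester 12 | CC(C)(C)[Si](C)(C)OC[C@]12O[Os-2]3(=O)(=O)([N+](C)(C)CC[N+]3(C)C)O[C@@H]2[C@H](OC(=O)c2ccccc2)C=C[C@@H]1OC(=O)c1ccccc1 | intermediate
14 | (1R,2R,3R,6S)-1-(hydroxymethyl)cyclohex-4-ene-1,2,3,6-tetrol 3,6-dibenzoate | O=C(O[C@H]1C=C[C@@H](OC(=O)c2ccccc2)[C@@H](O)[C@]1(O)CO)c1ccccc1 | target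

**Summary**

Total step count: 9. Longest linear sequence: 9 steps (1 to 14).

Steps most likely to fail:

Step 5. The bridging closure may not take place because both alkenyl arms must turn pseudo-axial, unproductive trans group selection may persist, or intermolecular metathesis may outrun cyclisation. Fallback: setting out from 8, the two closures are separated. First-generation Grubbs catalyst (CH2Cl2, 40 °C), which leaves the 1,1-disubstituted alkene alone, should give the cis-dioxasilepine 9, now isolated. Buffered TBAF then frees the open-chain (3S,4Z,6S)-2-({[tert-butyl(dimethyl)silyl]oxy}methyl)octa-1,4,7-triene-3,6-diol F1. An unbridged ring-closing metathesis of this 1,4,7-triene (second-generation Grubbs catalyst, CH2Cl2, 40 °C) closes the cyclohexa-1,4-diene directly, and the route is rejoined at 11.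

Step 7. Osmylation may take place at the wrong alkene (C4=C5), since the silyloxymethyl group offsets the electronic advantage of the trisubstituted alkene. Both alkenes may also be osmylated, or the doubly allylic diol may aromatise by loss of water before it reacts. Fallback: setting out from 10, both silicon groups are removed with unbuffered TBAF (THF, 0 °C) to give the triol (1S,4R)-2-(hydroxymethyl)cyclohexa-2,5-diene-1,4-diol F2. OsO4/TMEDA (CH2Cl2 with a little THF, −78 °C) then meets a third donor hydroxyl that sits on the C1=C2 alkene alone and should give the osmate ester triol F3. Selective silylation of the primary hydroxyl (TBSCl, imidazole, CH2Cl2, −20 °C) returns to the route at 12.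

Step 8. The osmate ester may be lost or suffer ligand exchange under acylating conditions, and acylation of the hindered O6 next to the quaternary carbon may be slow, leading to incomplete benzoylation or acyl scrambling. Fallback: setting out from 12, osmium is removed first (aqueous Na2SO3, THF, rt) to give the all-cis (1S,2R,3R,6S)-1-({[tert-butyl(dimethyl)silyl]oxy}methyl)cyclohex-4-ene-1,2,3,6-tetrol F4 (same spatial arrangement as 14; the C1 descriptor changes only through CIP priorities). The two allylic hydroxyls are then benzoylated regioselectively (BzCl 2.1 equiv, pyridine, −40 °C), the tertiary hydroxyl being inert and the C2 hydroxyl flanked on both sides, to give the 3,6-dibenzoate 7-O-silyl ether F5. HCl in MeOH removes the silyl group and the route is rejoined at 14.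

Further compounds
F1 | step 5 | (3S,4Z,6S)-2-({[tert-butyl(dimethyl)silyl]oxy}methyl)octa-1,4,7-triene-3,6-diol | C=C[C@H](O)/C=C\[C@H](O)C(=C)CO[Si](C)(C)C(C)(C)C
F2 | step 7 | (1S,4R)-2-(hydroxymethyl)cyclohexa-2,5-diene-1,4-diol | O[C@H]1C=C[C@@H](O)C=C1CO
F3 | step 7 | osmate ester of the triol: OsO2(TMEDA) (hexavalent osmium) bound through O1 and O2, free OH at C3, C6 and C7 | OC[C@]12O[Os-2]3(=O)(=O)([N+](C)(C)CC[N+]3(C)C)O[C@@H]2[C@H](O)C=C[C@@H]1O
F4 | step 8 | (1S,2R,3R,6S)-1-({[tert-butyl(dimethyl)silyl]oxy}methyl)cyclohex-4-ene-1,2,3,6-tetrol (all ring oxygens cis) | CC(C)(C)[Si](C)(C)OC[C@@]1(O)[C@H](O)[C@H](O)C=C[C@@H]1O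
F5 | step 8 | (1R,2R,3R,6S)-1-({[tert-butyl(dimethyl)silyl]oxy}methyl)cyclohex-4-ene-1,2,3,6-tetrol 3,6-dibenzoate | CC(C)(C)[Si](C)(C)OC[C@@]1(O)[C@H](O)[C@H](OC(=O)c2ccccc2)C=C[C@@H]1OC(=O)c1ccccc1
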